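The vessel on Wednesday gave me readings of target, and from those I had to think about a more dilute flask.

| flask | starting material | reagent | remark | time |
|---|---|---|---|---|
| Wednesday's | 0.32 M | 0.60 equiv (fed, over 3.0 min) | run made earlier; the fed solution adds 0.25 times the starting volume |  |
| flask | 0.21 M | 0.600 equiv (fed, over 3.0 min) | the fed solution adds 0.25 times the starting volume | 8.0 h |

Wednesday's run (percent of the starting material charged): time / h: target / % = 0.200: 20.0; 0.667: 9.6; 1.00: 4.7; 1.50: 2.6; 2.50: 1.3

(scatter of a reading: 0.3 percentage points)

- amounts and yields of target count crystals too
- charges are per starting volume, the dose included; the dosed solution carries all of it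
- given per volume of solution although it is solid: crystals
- steps under discussion: starting material + reagent -> intermediate + released group; intermediate <-> target; intermediate <-> isomer of the product; starting material + released group -> side product; crystals <-> target

- time, not beyond 8.0 h, at which the flask holds most target
- the amount of target, in percent of the starting material charged, at that time
- the first time at which target reaches 5.3%, in the same percent

I read Wednesday's table from the bottom. I took the last row, 1.3%, as a floor and reckoned only the excess above it. The rows at 0.667 h and 1.50 h carry excesses of 8.3 percentage points and 1.3 points, so the excess fell at a rate of 2.23 h⁻¹. That is a reading, with 0.3 points of scatter on each point. It gives 0.311 h: the drain life, the time in which the excess over the floor halves.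

Carried on to the last row of Wednesday's run, the excess comes to 0.14 points, less than the scatter, so the floor could stand. At 1.00 h the curve gives 5.25% against the 4.7% read. Run backwards to 0.200 h, it gives 24.8%, more than the 20.0% read, so the fall read on Wednesday does not reach back that far. I took that time as my own guess for the flask's peak, and expected after it a halving of the excess every 0.311 h.

The forecast held that “it is a kinetic product draining through the intermediate to the isomer”, which is kinetic control in the usual term. Its tail relaxes at about 1.7 per hour where I read 2.23 h⁻¹. It put the peak at 18% (range 10% to 30%) near 0.2 h (range 0.08 h to 0.45 h), and the asked level at 0.05 h (range 0.02 h to 0.12 h).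

The flask peaked at 17.8% at 0.229 h and passed the asked level at 0.0584 h, later than the forecast's time.

    starting material + reagent → intermediate + released group (k = 0.0190 L mol⁻¹ s⁻¹)
    intermediate ⇌ target (K = 3.90, k = 0.00700 s⁻¹)
    intermediate ⇌ isomer of the product (K = 240, k = 0.00430 s⁻¹)
    starting material + released group → side product (k = 0.0290 L mol⁻¹ s⁻¹)
    crystals ⇌ target, rate k5*(cs5 - [target]) while solid is left; crystals form when [target] > cs5 (solubility = 0.170 M, k = 0.0170 s⁻¹)

At the peak the flask still held 28.9% of its starting material. From 14.1% at 0.457 h, with the end amount 0.860% as floor, the drain life gives 5.63% at 0.915 h, and the flask held 6.52%. In the neighbouring flask, the same but for 2.40 equiv of reagent, whose peak was 34.3%, the longest time allowed spans 25.7 of the drain lives read on Wednesday, and its target ended at 1.24%.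

Readings and results were computed on assumed constants, and the scatter is random.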